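The route rests on cutting the saturated tether between C2' and C3' of the pentadecatrienyl chain. This bond lies two carbons from ring atom C5 of the 1,2-dioxolane and four from the diene. The key step, placed last, is a one-flask hydroboration/alkyl–alkyl Suzuki coupling that unites the finished C13 polyene and the finished peroxide by two-electron steps only. It exploits two footprints. O–C5–C1'–C2' is the skeleton of a 2,2-disubstituted oxetane, whose strain-releasing perhydrolysis sets C5 and leaves C2' as a primary alcohol, then bromide. C3'=C4' is the only monosubstituted alkene of a tridecatetraene. The precursors are a bromoethyl dioxolane ester and a B-alkyl-9-BBN.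

Key step: step 10

Numbering: side-chain carbons run from C1' (on ring atom C5) to C15'. The target is (3R,5S), with the two ring methyl groups trans.
Assumption: the (S)-BINOL-derived lanthanum–lithium catalyst is taken to deliver the methylide to the face of ketone 2 that gives (S)-3. If the sense of induction on this ketone is the opposite, the (R)-BINOL catalyst is used and nothing else changes.

Step 1
Reactants: 1 pentane-2,4-dione
Product: 2 1-(2-methyl-1,3-dioxolan-2-yl)propan-2-one
Conditions: HOCH2CH2OH (1.0 equiv), p-TsOH (cat.), toluene, reflux, Dean–Stark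
Reagents that add atoms: ethane-1,2-diol, OCCO
Why: Acid-catalysed ketalisation with azeotropic removal of water, in which one equivalent of diol should give mainly the monoketal, separable from diketal and diketone by distillation.

Step 2
Reactants: 2 1-(2-methyl-1,3-dioxolan-2-yl)propan-2-one
Product: 4 (2R)-2-methyl-2-[(2-methyl-1,3-dioxolan-2-yl)methyl]oxetane, via epoxide 3 (not isolated)
Conditions: La/Li3/(S)-BINOL3 complex (5 mol %), [2,4,6-(MeO)3C6H2]3P=O (5 mol %), Me2S(O)=CH2 (1.2 equiv), 5 Å MS, THF, rt; then more catalyst and phosphine oxide (15 mol % each), Me2S(O)=CH2 (1.2 equiv), 45 °C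
Reagents that add atoms: dimethyloxosulfonium methylide (two equivalents, one CH2 each), CS(C)(=O)=C
Why: Catalytic asymmetric Corey–Chaykovsky epoxidation of a methyl ketone, in which the binaphthoxide–phosphine oxide complex tells CH3 from CH2R and so sets the tertiary C–O centre, followed by oxirane-to-oxetane ring expansion with a second ylide that attacks only the epoxide CH2, leaves the stereocentre untouched and should raise the enantiomeric purity because the catalyst processes the major epoxide faster.

Step 3
Reactants: 4 (2R)-2-methyl-2-[(2-methyl-1,3-dioxolan-2-yl)methyl]oxetane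
Product: 6 (1S,5S)-1,5-dimethyl-2,6,7-trioxabicyclo[3.2.1]octane, via hydroperoxy alcohol 5 (not isolated)
Conditions: anhydrous H2O2 in Et2O (10 equiv), TMSOTf (0.2 equiv), Et2O, −78 to 0 °C; aqueous wash; then CSA (cat.), 4 Å MS, CH2Cl2, rt (kept in solution)
Reagents that add atoms: hydrogen peroxide, OO
Why: Lewis-acid-catalysed perhydrolysis of a tertiary oxetane, driven by release of ring strain, in which H2O2 attacks the more substituted carbon opposite to the ring oxygen (inversion, sets C5 of the target), followed by acid-catalysed peroxyketal exchange in which the OOH and the freed primary OH displace the glycol, the bridge allowing only one configuration at the ketal carbon.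

Step 4
Reactants: 6 (1S,5S)-1,5-dimethyl-2,6,7-trioxabicyclo[3.2.1]octane
Product: 7 methyl 2-[(3R,5S)-5-(2-hydroxyethyl)-3,5-dimethyl-1,2-dioxolan-3-yl]acetate
Conditions: CH2=C(OMe)OTBS (2 equiv), TiCl4 (1.1 equiv), CH2Cl2, −78 °C; then H2O
Reagents that add atoms: tert-butyl[(1-methoxyethenyl)oxy]dimethylsilane, C=C(OC)O[Si](C)(C)C(C)(C)C
Why: Lewis-acid displacement of a 3-alkoxy-1,2-dioxolane by a silyl ketene acetal through a peroxycarbenium ion (Mukaiyama-type addition), in which TiCl4 binds the most basic oxygen O2, C1–O2 ionises, and the nucleophile should enter anti to the departing titanium alkoxide arm that stays tied to C5, which sets C3 of the target with inversion and places the two arms trans.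

Step 5
Reactants: 7 methyl 2-[(3R,5S)-5-(2-hydroxyethyl)-3,5-dimethyl-1,2-dioxolan-3-yl]acetate
Product: 9 methyl 2-[(3R,5R)-5-(2-bromoethyl)-3,5-dimethyl-1,2-dioxolan-3-yl]acetate, via mesylate 8 (not isolated)
Conditions: MsCl, Et3N, CH2Cl2, 0 °C; then LiBr, acetone, rt
Reagents that add atoms: methanesulfonyl chloride (atoms stay only in 8), CS(=O)(=O)Cl; lithium bromide, [Li+].[Br-]
Why: Mesylation and Finkelstein-type SN2 displacement at an unhindered primary carbon, free of phosphines and strong base, so that peroxide, ester and both quaternary centres stay untouched (the C5 descriptor changes only because bromine raises the CIP rank of the arm).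

Step 6
Reactants: 10 (Z)-pent-2-en-1-ol
Product: 11 (Z)-1-bromopent-2-ene
Conditions: PBr3 (0.4 equiv), pyridine (cat.), Et2O, −10 °C
Reagents that add atoms: phosphorus tribromide, BrP(Br)Br
Why: SN2-type bromination of a primary allylic alcohol through its phosphite ester, the low temperature preserving the Z geometry and suppressing allylic transposition.

Step 7
Reactants: 11 (Z)-1-bromopent-2-ene
Product: 12 (Z)-hept-4-en-1-yne
Conditions: HC≡CMgBr, CuBr·SMe2 (10 mol %), THF, 0 °C to rt
Reagents that add atoms: ethynylmagnesium bromide, C#C[Mg]Br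
Why: Copper(I)-catalysed coupling of an alkynyl Grignard reagent with a primary allylic bromide, which should occur at the α-carbon (SN2) with retention of the Z geometry to give the skipped enyne.

Step 8
Reactants: 13 pent-4-enal
Product: 14 (1E)-1-iodohexa-1,5-diene
Conditions: CrCl2 (6 equiv), CHI3 (2 equiv), dioxane–THF, 0 °C to rt
Reagents that add atoms: iodoform, IC(I)I
Why: Takai olefination, in which the gem-dichromium species from CHI3 adds to the aldehyde and eliminates to the E-vinyl iodide while the terminal alkene stays inert.

Step 9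
Reactants: 12 (Z)-hept-4-en-1-yne; 14 (1E)-1-iodohexa-1,5-diene
Product: 16 (5E,7E,10Z)-trideca-1,5,7,10-tetraene, via alkenylzirconocene 15 (not isolated)
Conditions: Cp2Zr(H)Cl (1.1 equiv), THF, rt, dark; then 14, Pd(PPh3)4 (5 mol %), rt
Reagents that add atoms: zirconocene hydrochloride (zirconium stays only in 15), [H][Zr](Cl)(C1C=CC=C1)C1C=CC=C1
Why: syn-Hydrozirconation of the terminal alkyne places zirconium at the chain end to give the E-alkenyl metal without touching the internal Z-alkene, and the palladium-catalysed Negishi-type alkenyl–alkenyl coupling proceeds with retention at both partners under neutral conditions, which gives the E,E-diene.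

Step 10
Reactants: 16 (5E,7E,10Z)-trideca-1,5,7,10-tetraene; 9 methyl 2-[(3R,5R)-5-(2-bromoethyl)-3,5-dimethyl-1,2-dioxolan-3-yl]acetate
Product: 18 methyl 2-[(3R,5S)-3,5-dimethyl-5-[(7E,9E,12Z)-pentadeca-7,9,12-trien-1-yl]-1,2-dioxolan-3-yl]acetate, via B-alkyl-9-BBN 17 (not isolated)
Conditions: 16 (1.3 equiv), 9-BBN-H (1.25 equiv), THF, 0 °C to rt; then 9, Pd(OAc)2 (4 mol %), PCy3 (8 mol %), K3PO4·H2O (1.3 equiv), THF, rt
Reagents that add atoms: 9-borabicyclo[3.3.1]nonane (boron stays only in 17, only hydrogen reaches 18), [H]B1C2CCCC1CCC2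
Why: 9-BBN adds anti-Markovnikov to C1=C2 of 16, the only monosubstituted alkene (the three 1,2-disubstituted alkenes, two of them conjugated, should react far more slowly), to give 17. Pd(0)/PCy3 then enters the primary C–Br bond of 9 by an SN2-type oxidative addition, the hydroxide-activated borate of 17 hands its primary alkyl group to palladium, and reductive elimination, made faster than β-hydride elimination by the bulky electron-rich phosphine, forms the C2'–C3' bond; the closest known reaction type is the room-temperature B-alkyl Suzuki–Miyaura coupling of unactivated primary alkyl bromides. No ring is closed and no stereocentre is made; the quaternary centres C3 and C5 are not touched and the alkene geometries are carried through unchanged. The step needs selectivity for C–Br over the O–O bond, which the substrate secures by the steric shielding of a peroxide flanked by two fully substituted carbons, helped by room temperature, catalytic phosphine and a weak base that should not trigger retro-oxa-Michael opening at C3. It also needs a two-electron pathway, because a radical at C3' would close 5-exo onto the diene; the organoboron nucleophile and Pd/PCy3 avoid such a radical.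

Compound list
1 | pentane-2,4-dione | CC(=O)CC(C)=O | starting material
2 | 1-(2-methyl-1,3-dioxolan-2-yl)propan-2-one | CC(=O)CC1(C)OCCO1 | intermediate
3 | (2S)-2-methyl-2-[(2-methyl-1,3-dioxolan-2-yl)methyl]oxirane | O1C[C@]1(C)CC2(C)OCCO2 | intermediate
4 | (2R)-2-methyl-2-[(2-methyl-1,3-dioxolan-2-yl)methyl]oxetane | O1CC[C@]1(C)CC2(C)OCCO2 | intermediate
5 | (3S)-3-hydroperoxy-3-methyl-4-(2-methyl-1,3-dioxolan-2-yl)butan-1-ol | OCC[C@](C)(OO)CC1(C)OCCO1 | intermediate
6 | (1S,5S)-1,5-dimethyl-2,6,7-trioxabicyclo[3.2.1]octane | C1C[C@@]2(C)C[C@@](C)(O1)OO2 | intermediate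
7 | methyl 2-[(3R,5S)-5-(2-hydroxyethyl)-3,5-dimethyl-1,2-dioxolan-3-yl]acetate | OCC[C@@]1(C)C[C@](C)(CC(=O)OC)OO1 | intermediate
8 | methyl 2-[(3R,5S)-5-(2-methylsulfonyloxyethyl)-3,5-dimethyl-1,2-dioxolan-3-yl]acetate | CS(=O)(=O)OCC[C@@]1(C)C[C@](C)(CC(=O)OC)OO1 | intermediate
9 | methyl 2-[(3R,5R)-5-(2-bromoethyl)-3,5-dimethyl-1,2-dioxolan-3-yl]acetate | BrCC[C@@]1(C)C[C@](C)(CC(=O)OC)OO1 | intermediate
10 | (Z)-pent-2-en-1-ol | CC/C=C\CO | starting material
11 | (Z)-1-bromopent-2-ene | CC/C=C\CBr | intermediate
12 | (Z)-hept-4-en-1-yne | CC/C=C\CC#C | intermediate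
13 | pent-4-enal | C=CCCC=O | starting material
14 | (1E)-1-iodohexa-1,5-diene | C=CCC/C=C/I | intermediate
15 | chlorobis(cyclopentadienyl)[(1E,4Z)-hepta-1,4-dien-1-yl]zirconium (Cp rings drawn σ-bound) | CC/C=C\C/C=C/[Zr](Cl)(C1C=CC=C1)C1C=CC=C1 | intermediate
16 | (5E,7E,10Z)-trideca-1,5,7,10-tetraene | C=CCC/C=C/C=C/C/C=C\CC | intermediate
17 | 9-[(5E,7E,10Z)-trideca-5,7,10-trien-1-yl]-9-borabicyclo[3.3.1]nonane | CC/C=C\C/C=C/C=C/CCCCB1C2CCCC1CCC2 | intermediate
18 | methyl 2-[(3R,5S)-3,5-dimethyl-5-[(7E,9E,12Z)-pentadeca-7,9,12-trien-1-yl]-1,2-dioxolan-3-yl]acetate | CC/C=C\C/C=C/C=C/CCCCCC[C@@]1(C)C[C@](C)(CC(=O)OC)OO1 | target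

Total step count: 10. Longest linear sequence: 6 (steps 1 to 5, then step 10).

Steps most likely to fail

(a) Step 10. Several processes may interfere:
- The electron-rich phosphine or Pd(0) may attack the O–O bond.
- The basic medium may open the ring at C3 by a retro-oxa-Michael reaction and so scramble C3.
- Palladium hydrides from β-hydride elimination may move the skipped alkenes into conjugation.

The fallback makes the same bond by a phosphine-free and base-free nickel-catalysed alkyl–alkyl Negishi coupling at low temperature. It sets out from 9 and 16 and comes back at 18. NaI in acetone turns 9 into the iodide F1. Et2BH hydroborates the terminal alkene of 16 to the diethyl(alkyl)borane F2. Boron–zinc exchange with Et2Zn gives the dialkylzinc F3. F3 couples with F1 under Ni(acac)2 (10 mol %) and 4-fluorostyrene (20 mol %) in THF–NMP at −35 °C to give 18.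

(b) Step 3. Cationic character at the tertiary carbon may erode its configuration. It may also trigger Grob-type cleavage of the bond between the ring CH2 and the ketal carbon. The ketal carbon may be over-peroxidised. No other stereospecific entry to a tertiary C–OO centre is at hand. The fallback therefore avoids an electrophilic C5 altogether, forms the C–O bond by nucleophilic conjugate addition and separates enantiomers afterwards. It sets out from 4 (material made without the chiral catalyst serves as well) and comes back at 7.
- Aqueous HCl in THF removes the ketal and eliminates the oxetane oxygen to give the hydroxy enone F4.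
- H2O2 (30 %) with catalytic LiOH in MeOH at 0 °C adds to the β,β-disubstituted enone to give the peroxyhemiketal F5.
- CSA over 4 Å MS closes F5 to the racemic bicycle, that is 6 together with its enantiomer F6.
- The conditions of step 4 then give 7 together with its enantiomer F7, and chromatography on a chiral stationary phase delivers 7.

(c) Step 4. TiCl4 may ionise the C1–O7 (peroxide) bond instead of C1–O2. It may consume the acid-labile ketene acetal. The nucleophile may also attack both faces of the peroxycarbenium ion. The fallback brings in the acetate arm at a lower oxidation level with the most robust nucleophile for such ions. It sets out from 6 and comes back at 7.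
- Hosomi–Sakurai allylation (allyltrimethylsilane, SnCl4, CH2Cl2, −78 °C) gives the allyl dioxolane F8.
- Ozonolysis (O3, CH2Cl2, −78 °C; Me2S) gives the aldehyde F9.
- Pinnick oxidation (NaClO2, NaH2PO4, 2-methylbut-2-ene) gives the acid F10.
- TMSCHN2 in MeOH–toluene gives 7.

Further compounds
F1 | step 10 | methyl 2-[(3R,5R)-5-(2-iodoethyl)-3,5-dimethyl-1,2-dioxolan-3-yl]acetate | ICC[C@@]1(C)C[C@](C)(CC(=O)OC)OO1
F2 | step 10 | diethyl[(5E,7E,10Z)-trideca-5,7,10-trien-1-yl]borane | CC/C=C\C/C=C/C=C/CCCCB(CC)CC
F3 | step 10 | bis[(5E,7E,10Z)-trideca-5,7,10-trien-1-yl]zinc | CC/C=C\C/C=C/C=C/CCCC[Zn]CCCC/C=C/C=C/C/C=C\CC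
F4 | step 3 | (E)-6-hydroxy-4-methylhex-3-en-2-one | CC(=O)/C=C(\C)CCO
F5 | step 3 | 5-(2-hydroxyethyl)-3,5-dimethyl-1,2-dioxolan-3-ol (racemic, both C3 epimers) | OCCC1(C)CC(C)(O)OO1
F6 | step 3 | (1R,5R)-1,5-dimethyl-2,6,7-trioxabicyclo[3.2.1]octane (enantiomer of 6) | C1C[C@]2(C)C[C@](C)(O1)OO2
F7 | step 3 | methyl 2-[(3S,5R)-5-(2-hydroxyethyl)-3,5-dimethyl-1,2-dioxolan-3-yl]acetate (enantiomer of 7) | OCC[C@]1(C)C[C@@](C)(CC(=O)OC)OO1
F8 | step 4 | 2-[(3S,5S)-3,5-dimethyl-5-(prop-2-en-1-yl)-1,2-dioxolan-3-yl]ethan-1-ol | OCC[C@@]1(C)C[C@](C)(CC=C)OO1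
F9 | step 4 | 2-[(3R,5S)-5-(2-hydroxyethyl)-3,5-dimethyl-1,2-dioxolan-3-yl]acetaldehyde | OCC[C@@]1(C)C[C@](C)(CC=O)OO1
F10 | step 4 | 2-[(3R,5S)-5-(2-hydroxyethyl)-3,5-dimethyl-1,2-dioxolan-3-yl]acetic acid | OCC[C@@]1(C)C[C@](C)(CC(=O)O)OO1
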